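**Retrosynthetic overview**
- Target ⇐ α-face hydride reduction of the 6α-angeloyloxy-8α-hydroxy-7-ketone ⇐ O6 esterification with angelic acid ⇐ C6 hydroxylation of the 8α-hydroxy-7-ketone enolate.
- 12E,14-Diene ⇐ SO2 extrusion from a 2-alkyl-3-methyl-3-sulfolene, a masked diene carried through the acid and oxidant steps.
- 8α-OH and C7=O ⇐ α-face ketohydroxylation of a Δ7 alkene.
- Ring A, then ring B, in one operation (C5, C9, C10 set) ⇐ catalytic asymmetric proton-initiated chair–chair bicyclization of the complete acyclic C20 chain, ended by loss of H-7, as in the labdane cyclase step.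
- Acyclic C20 precursor ⇐ (2E,6E)-farnesyl bromide + 3-methyl-3-sulfolene.

Assumption: labdane numbering is used (α = face opposite the C10 methyl), the target being (5S,6R,7S,8S,9R,10S)-6α-angeloyloxy-labda-12E,14-diene-7β,8α-diol; 3-methyl-3-sulfolene, (2E,6E)-farnesyl bromide and angelic acid are bought.

**Step 1**
Reactants: 1 3-methyl-2,5-dihydrothiophene 1,1-dioxide (3-methyl-3-sulfolene); 2 (2E,6E)-farnesyl bromide
Product: 4 rac-3-methyl-2-[(2E,6E)-3,7,11-trimethyldodeca-2,6,10-trien-1-yl]-2,5-dihydrothiophene 1,1-dioxide, via 2-lithio-3-methyl-3-sulfolene 3 (not isolated)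
Conditions: 1 (1.5 equiv), 2 (1 equiv), THF/HMPA 4:1, −78 °C; LiN(SiMe3)2 (1.5 equiv) added dropwise to the mixture, 30 min; aq NH4Cl
Reagents that add atoms: none
Why: Sulfolene alkylation (1-metallo-1,3-diene equivalent): deprotonation at C2 gives the allyl anion with the methyl on its central carbon (hence C2, not C5), and it is trapped by SN2 reaction at the primary allylic bromide before it can ring-open, both E alkenes being retained; the new C2 centre is racemic and is lost in step 4.

**Step 2**
Reactants: 4 rac-2-farnesyl-3-methyl-3-sulfolene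
Product: 5 3-methyl-2-{[(1S,4aS,8aS)-2,5,5,8a-tetramethyl-1,4,4a,5,6,7,8,8a-octahydronaphthalen-1-yl]methyl}-2,5-dihydrothiophene 1,1-dioxide (SO2 adduct of labda-7,12E,14-triene; 5α-H, 9α-H, 10β-CH3; about 1:1 at the sulfolene C2 = labdane C12)
Conditions: confined chiral imidodiphosphorimidate (IDPi) Brønsted acid (the antipode that turns (3E,7E)-homofarnesol into (−)-ambrox), 5 mol %, perfluoro-tert-butanol, −20 °C, 2–3 d; then NaHCO3
Reagents that add atoms: none
Why: Proposed new method: the confined acid protonates the terminal isopropylidene alkene in its pocket and the (E,E)-triene folds chair–chair so that ring A and then ring B close by anti additions (E geometry gives the trans ring fusion with 5α-H, 10β-CH3 and 9α-H), the C8 cation then losing the aligned axial 7α-H to the counter-anion to give the Δ7 alkene while the sulfonyl-deactivated, geometrically remote sulfolene alkene stays out; the closest known reactions are the IDPi/fluoroalcohol-catalysed asymmetric bicyclization of homofarnesol to ambrox (hydroxyl-terminated) and the superacid cyclization of farnesyl sulfones and acetates to drim-7-enes (proton-loss terminated), and the step copies the protonation-initiated cyclase step that turns geranylgeranyl diphosphate into the labdane bicycle.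

**Step 3**
Reactants: 5 SO2 adduct of labda-7,12E,14-triene
Product: 6 SO2 adduct of 8α-hydroxylabda-12E,14-dien-7-one, i.e. 3-methyl-2-{[(1R,2S,4aS,8aS)-2-hydroxy-2,5,5,8a-tetramethyl-3-oxodecahydronaphthalen-1-yl]methyl}-2,5-dihydrothiophene 1,1-dioxide (about 1:1 at the sulfolene C2)
Conditions: RuCl3 (1 mol %), KHSO5 (as 2KHSO5·KHSO4·K2SO4, 2.2 equiv KHSO5), NaHCO3, EtOAc/MeCN/H2O 6:6:1, 20 °C, 15–30 min
Reagents that add atoms: potassium peroxymonosulfate KHSO5, [K+].[O-]S(=O)(=O)OO (both new oxygen atoms, passed on through RuO4, O=[Ru](=O)(=O)=O, formed from RuCl3 in the flask)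
Why: RuO4-catalysed ketohydroxylation: the electrophilic oxidant adds [3+2] to the electron-rich trisubstituted Δ7 alkene from the α face (opposite the axial C10 methyl and the β C9 substituent), and oxidative collapse of the ruthenate ester gives the C7 ketone and the tertiary 8α-alcohol (C8 is set by this syn α-face addition), the doubly sulfonyl-flanked sulfolene alkene reacting more slowly.

**Step 4**
Reactants: 6 SO2 adduct of 8α-hydroxylabda-12E,14-dien-7-one
Product: 7 8α-hydroxylabda-12E,14-dien-7-one (5α-H, 9α-H, 10β-CH3)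
Conditions: toluene/pyridine 10:1, 110 °C, argon sweep, 1–2 h
Reagents that add atoms: none
Why: Thermal cheletropic (disrotatory) extrusion of SO2 from the 2-substituted 3-sulfolene turns the C2 substituent outwards, so both C12 epimers converge on the 12E-diene; the ketol is not touched under these buffered conditions.

**Step 5**
Reactants: 7 8α-hydroxylabda-12E,14-dien-7-one
Product: 9 6α,8α-dihydroxylabda-12E,14-dien-7-one, via dipotassium alkoxide enolate 8 (not isolated)
Conditions: KN(SiMe3)2 (2.5 equiv), THF, −78 °C, 45 min; 2-(phenylsulfonyl)-3-phenyloxaziridine (1.5 equiv), −78 °C, 30 min; AcOH at −78 °C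
Reagents that add atoms: 2-(phenylsulfonyl)-3-phenyloxaziridine (Davis oxaziridine), O=S(=O)(N1OC1c1ccccc1)c1ccccc1
Why: Davis enolate hydroxylation: the ketone can enolize only towards C6 (C8 is quaternary) and the oxaziridine attacks the potassium enolate from the α face because the β face of C6 is blocked by the two syn-axial methyls (C10 and 4β), giving the equatorial 6α-alcohol, which is also the thermodynamic epimer; the diene does not react at −78 °C.

**Step 6**
Reactants: 9 6α,8α-dihydroxylabda-12E,14-dien-7-one; 10 angelic acid ((Z)-2-methylbut-2-enoic acid)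
Product: 12 6α-angeloyloxy-8α-hydroxylabda-12E,14-dien-7-one, via angelic 2,4,6-trichlorobenzoic anhydride 11 (not isolated)
Conditions: 10 (3 equiv), 2,4,6-Cl3C6H2COCl (3 equiv), Et3N (6 equiv), toluene, 20 °C, 2 h; then 9, toluene, 70 °C, 24 h (no DMAP)
Reagents that add atoms: none
Why: Yamaguchi-type esterification through the mixed anhydride, run without DMAP so that the Z (angelate) geometry is not isomerized to tiglate; only the secondary 6α-OH is acylated because the tertiary 8α-OH is too hindered, and no stereocentre is changed.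

**Step 7**
Reactants: 12 6α-angeloyloxy-8α-hydroxylabda-12E,14-dien-7-one
Product: 13 6α-angeloyloxy-labda-12E,14-diene-7β,8α-diol (target, CNP0189082.1)
Conditions: NaBH4 (1.5 equiv), CeCl3·7H2O (1.5 equiv), MeOH, −40 °C, 1 h; AcOH quench
Reagents that add atoms: none
Why: Luche-type hydride reduction: hydride adds axially from the α face of the C7 ketone (the β face is shielded by the adjacent axial 8β-methyl) to give the equatorial 7β-alcohol trans to the 8α-OH, and the near-neutral CeCl3 medium at low temperature suppresses O6 to O7 acyl migration and leaves the enoate and diene alone.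

**Compound list**
1 | 3-methyl-2,5-dihydrothiophene 1,1-dioxide (3-methyl-3-sulfolene) | CC1=CCS(=O)(=O)C1 | starting material
2 | (2E,6E)-farnesyl bromide | CC(C)=CCC/C(C)=C/CC/C(C)=C/CBr | starting material
3 | 2-lithio-3-methyl-3-sulfolene | [Li+].CC1=CCS(=O)(=O)[CH-]1 | intermediate
4 | rac-3-methyl-2-[(2E,6E)-3,7,11-trimethyldodeca-2,6,10-trien-1-yl]-2,5-dihydrothiophene 1,1-dioxide | CC(C)=CCC/C(C)=C/CC/C(C)=C/CC1C(C)=CCS1(=O)=O | intermediate
5 | SO2 adduct of labda-7,12E,14-triene (5α-H, 9α-H, 10β-CH3; epimers at sulfolene C2) | O=S1(=O)CC=C(C)C1C[C@H]1C(C)=CC[C@H]2C(C)(C)CCC[C@@]21C | intermediate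
6 | SO2 adduct of 8α-hydroxylabda-12E,14-dien-7-one (epimers at sulfolene C2) | O=S1(=O)CC=C(C)C1C[C@H]1[C@](C)(O)C(=O)C[C@H]2C(C)(C)CCC[C@@]21C | intermediate
7 | 8α-hydroxylabda-12E,14-dien-7-one | C=C/C(C)=C/C[C@H]1[C@](C)(O)C(=O)C[C@H]2C(C)(C)CCC[C@@]21C | intermediate
8 | dipotassium 8-alkoxide C6–C7 enolate of 7 | C=C/C(C)=C/C[C@H]1[C@](C)([O-])C([O-])=C[C@H]2C(C)(C)CCC[C@@]21C.[K+].[K+] | intermediate
9 | 6α,8α-dihydroxylabda-12E,14-dien-7-one | C=C/C(C)=C/C[C@H]1[C@](C)(O)C(=O)[C@H](O)[C@H]2C(C)(C)CCC[C@@]21C | intermediate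
10 | angelic acid ((Z)-2-methylbut-2-enoic acid) | C/C=C(/C)C(=O)O | starting material
11 | angelic 2,4,6-trichlorobenzoic anhydride | C/C=C(/C)C(=O)OC(=O)c1c(Cl)cc(Cl)cc1Cl | intermediate
12 | 6α-angeloyloxy-8α-hydroxylabda-12E,14-dien-7-one | C=C/C(C)=C/C[C@H]1[C@](C)(O)C(=O)[C@H](OC(=O)/C(C)=C\C)[C@H]2C(C)(C)CCC[C@@]21C | intermediate
13 | (5S,6R,7S,8S,9R,10S)-6α-angeloyloxy-labda-12E,14-diene-7β,8α-diol | C=C/C(C)=C/C[C@H]1[C@](C)(O)[C@@H](O)[C@H](OC(=O)/C(C)=C\C)[C@H]2C(C)(C)CCC[C@@]21C | target

**Step count and risks**
Total steps: 7. Longest linear sequence: 7 (from 1 and 2 to 13; angelic acid 10 enters at step 6).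

Three steps most likely to fail:

- **Step 2** (enantioselectivity, and Δ7 versus Δ8(17)/Δ8(9) termination in a cyclization with no heteroatom terminator). The fallback sets out from 4 and splits the cyclization into a reagent-controlled and a substrate-controlled stage. Stoichiometric Lewis-acid-assisted chiral Brønsted acid, (R)-2-(2-fluorobenzyloxy)-2'-hydroxy-1,1'-binaphthyl·SnCl4 (the antipode leading to the normal, ambrox-type series; toluene, −78 °C), closes only ring A enantioselectively. This gives mainly the monocyclic 3-methyl-2-{(2E)-3-methyl-5-[(1S)-2,6,6-trimethylcyclohex-2-en-1-yl]pent-2-en-1-yl}-2,5-dihydrothiophene 1,1-dioxide F1, with its exocyclic alkene isomer and some 5. The crude mixture is then treated with FSO3H in 2-nitropropane at −78 °C. This reprotonates the ring alkene and closes ring B under control of the C5 centre, under superacid conditions known to end farnesyl sulfone cyclizations at the Δ7 alkene. The fallback comes back to the route at 5.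

- **Step 3** (competition of the sulfolene alkene for the ruthenium oxidant, or over-oxidation). The fallback sets out from 5 and replaces the one-step ketohydroxylation by osmylation followed by alcohol oxidation. OsO4 (2–5 mol %), quinuclidine (10 mol %) and N-methylmorpholine N-oxide in acetone/H2O at 20 °C dihydroxylate the electron-rich Δ7 alkene from the α face and stop at the diol. This gives the SO2 adduct of labda-12E,14-diene-7α,8α-diol F2. IBX in DMSO at 20 °C then oxidizes the secondary 7α-OH without glycol cleavage. The fallback comes back to the route at 6.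

- **Step 6** (slow acylation of the hindered ketol OH, angelate to tiglate isomerization, base-induced ketol transposition at 70 °C). The fallback sets out from 9 and builds the Z-enoate on the substrate instead of transferring it. Esterification of 9 with 2-[bis(2,2,2-trifluoroethoxy)phosphoryl]propanoic acid (DCC, catalytic DMAP, CH2Cl2, 0 to 20 °C) gives 8α-hydroxy-7-oxolabda-12E,14-dien-6α-yl 2-[bis(2,2,2-trifluoroethoxy)phosphoryl]propanoate F3. Still–Gennari olefination with acetaldehyde (KN(SiMe3)2 1.05 equiv, 18-crown-6, THF, −78 °C) then forms the angelate with kinetic Z selectivity. The fallback comes back to the route at 12.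

**Further compounds**
F1 | step 2 | 3-methyl-2-{(2E)-3-methyl-5-[(1S)-2,6,6-trimethylcyclohex-2-en-1-yl]pent-2-en-1-yl}-2,5-dihydrothiophene 1,1-dioxide (epimers at sulfolene C2) | O=S1(=O)CC=C(C)C1C/C=C(\C)CC[C@H]1C(C)(C)CCC=C1C
F2 | step 3 | SO2 adduct of labda-12E,14-diene-7α,8α-diol (epimers at sulfolene C2) | O=S1(=O)CC=C(C)C1C[C@H]1[C@](C)(O)[C@H](O)C[C@H]2C(C)(C)CCC[C@@]21C
F3 | step 6 | 8α-hydroxy-7-oxolabda-12E,14-dien-6α-yl 2-[bis(2,2,2-trifluoroethoxy)phosphoryl]propanoate (epimers at the phosphonate α-carbon) | C=C/C(C)=C/C[C@H]1[C@](C)(O)C(=O)[C@H](OC(=O)C(C)P(=O)(OCC(F)(F)F)OCC(F)(F)F)[C@H]2C(C)(C)CCC[C@@]21C
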